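**Retrosynthetic overview**

- Feature: numbering the ring from the tertiary carbinol C1 (which carries C7H2OBz) through C2=C3 to C4 (OBz), C5 (OH) and C6 (OH), the oxygens on C1 and C4 stand at the two allylic ends of the C2=C3 alkene. This 1,4-dioxygenated 2-ene is the retron of a diene/dioxygen [4+2] adduct.
- C4–OBz is traced back to SN2 inversion of a cis-1,4-diol. C1–O and C4–O are traced back to an endoperoxide from singlet oxygen and a C1=C2–C3=C4 diene, in which a free C6 hydroxyl and a trans C5 silyl ether choose the face.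
- The diene comes from the ethyl ester of the (5R,6R)-trans-dihydrodiol, and that from the enzymatic cis-dihydrodiol of ethyl benzoate. C5 is inverted on the tetrahydro compound, because an activated C5 carbinol of the cis-diene has an anti-periplanar C6–H and would aromatise; C3=C4 is then restored by bromination and dehydrobromination.
- Rings: the carbocycle is the arene ring throughout. The only ring closed is the peroxide bridge (step 11), and it is opened again in step 12.

Key step: step 11

Remark: locants C1–C7 as defined above are kept for every intermediate, "α" is the face of the C6 oxygen and "β" the other face; ethyl benzoate is assumed to be dihydroxylated by toluene dioxygenase with the 2,3-regiochemistry and (5S,6R) sense that the enzyme shows with monosubstituted benzenes.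

**Route**

Step 1
Reactants: 1 ethyl benzoate
Product: 2 ethyl (5S,6R)-5,6-dihydroxycyclohexa-1,3-diene-1-carboxylate (cis-diol, both hydroxyls α)
Conditions: E. coli JM109(pDTG601) whole cells (toluene dioxygenase), air, glucose, phosphate buffer pH 6.8, 30–35 °C; EtOAc extraction
Reagents that add atoms: dioxygen, O=O
Why: Enzymatic arene cis-dihydroxylation, in which the dioxygenase should add both oxygens of O2 to the ortho and meta carbons from one face, so that C5 (S) and C6 (R) are set by the enzyme.

Step 2
Reactants: 2 ethyl (5S,6R)-5,6-dihydroxycyclohexa-1,3-diene-1-carboxylate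
Product: 3 ethyl (5S,6R)-5,6-dihydroxycyclohex-1-ene-1-carboxylate
Conditions: KO2C–N=N–CO2K (potassium azodicarboxylate), AcOH, MeOH, 0 °C
Reagents that add atoms: none
Why: Diimide reduction, whose concerted syn transfer of H2 should take the less substituted C3=C4 bond and spare the trisubstituted, ester-bearing C1=C2 bond, so that the later activation at C5 cannot end in aromatisation; no stereocentre is touched.

Step 3
Reactants: 3 ethyl (5S,6R)-5,6-dihydroxycyclohex-1-ene-1-carboxylate; 4 benzoic acid
Product: 5 ethyl (5R,6R)-5-(benzoyloxy)-6-hydroxycyclohex-1-ene-1-carboxylate (C5 benzoate β, C6 hydroxyl α)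
Conditions: BzOH, PPh3, DIAD (diisopropyl azodicarboxylate), THF, 0 °C to rt; chromatographic removal of any regioisomer
Reagents that add atoms: benzoic acid (4), OC(=O)c1ccccc1
Why: Mitsunobu reaction, in which the unhindered C5 hydroxyl should be activated in preference to the C6 hydroxyl (flanked by the ester-bearing sp2 carbon and hydrogen-bonded to the ester carbonyl) and SN2 attack of benzoate inverts C5 from S to R.

Step 4
Reactants: 5 ethyl (5R,6R)-5-(benzoyloxy)-6-hydroxycyclohex-1-ene-1-carboxylate; 6 benzoyl chloride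
Product: 7 ethyl (5R,6R)-5,6-bis(benzoyloxy)cyclohex-1-ene-1-carboxylate (trans dibenzoate)
Conditions: BzCl, pyridine, DMAP (cat.), CH2Cl2, 0 °C to rt
Reagents that add atoms: benzoyl chloride (6), O=C(Cl)c1ccccc1
Why: DMAP-catalysed acylation of the remaining secondary alcohol, which also deactivates the allylic C6–H towards hydrogen abstraction in step 5.

Step 5
Reactants: 7 ethyl (5R,6R)-5,6-bis(benzoyloxy)cyclohex-1-ene-1-carboxylate
Product: 8 ethyl (5R,6R)-5,6-bis(benzoyloxy)-3-bromocyclohex-1-ene-1-carboxylate (both C3 epimers)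
Conditions: NBS, AIBN (cat.), PhCF3, 80 °C
Reagents that add atoms: N-bromosuccinimide, O=C1CCC(=O)N1Br
Why: Wohl–Ziegler allylic bromination, which should occur at the C3 methylene (γ to the ester) and not at the acyloxy-bearing C6–H, as in the classical route to arene trans-dihydrodiol diesters; the C3 configuration is lost in step 6.

Step 6
Reactants: 8 ethyl (5R,6R)-5,6-bis(benzoyloxy)-3-bromocyclohex-1-ene-1-carboxylate
Product: 9 ethyl (5R,6R)-5,6-bis(benzoyloxy)cyclohexa-1,3-diene-1-carboxylate
Conditions: DBU, THF, 0 °C to rt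
Reagents that add atoms: none
Why: E2 dehydrobromination restores C3=C4 in conjugation with the enoate, and the trans diester has no hydrogen anti-periplanar to either benzoate, so loss of benzoic acid with aromatisation is not expected.

Step 7
Reactants: 9 ethyl (5R,6R)-5,6-bis(benzoyloxy)cyclohexa-1,3-diene-1-carboxylate
Product: 10 ethyl (5R,6R)-5,6-dihydroxycyclohexa-1,3-diene-1-carboxylate (trans-diol; C5 hydroxyl β, C6 hydroxyl α)
Conditions: NaOEt (cat.), EtOH, 0 °C to rt
Reagents that add atoms: none
Why: Zemplén-type transesterification removes both benzoates as ethyl benzoate, while exchange at the ethyl dienoate is degenerate.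

Step 8
Reactants: 10 ethyl (5R,6R)-5,6-dihydroxycyclohexa-1,3-diene-1-carboxylate; 11 tert-butyldimethylsilyl chloride
Product: 12 ethyl (5R,6R)-5-(tert-butyldimethylsilyloxy)-6-hydroxycyclohexa-1,3-diene-1-carboxylate
Conditions: TBSCl (1.1 equiv), imidazole, DMF, −20 to 0 °C
Reagents that add atoms: tert-butyldimethylsilyl chloride (11), CC(C)(C)[Si](C)(C)Cl
Why: Regioselective silylation, in which the C5 hydroxyl remote from the C1 substituent should react before the C6 hydroxyl (hindered by the ester and hydrogen-bonded to it), in line with the distal selectivity known for arene dihydrodiols.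

Step 9
Reactants: 12 ethyl (5R,6R)-5-(tert-butyldimethylsilyloxy)-6-hydroxycyclohexa-1,3-diene-1-carboxylate
Product: 13 [(5R,6R)-5-(tert-butyldimethylsilyloxy)-6-hydroxycyclohexa-1,3-dien-1-yl]methanol
Conditions: iBu2AlH (3.5 equiv), CH2Cl2, −78 °C; aq. KNaC4H4O6 (potassium sodium tartrate)
Reagents that add atoms: none
Why: 1,2-Reduction of the conjugated ester by the aluminium hydride at low temperature gives the primary allylic alcohol C7–OH and leaves silyl ether and diene alone.

Step 10
Reactants: 13 [(5R,6R)-5-(tert-butyldimethylsilyloxy)-6-hydroxycyclohexa-1,3-dien-1-yl]methanol; 6 benzoyl chloride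
Product: 14 [(5R,6R)-5-(tert-butyldimethylsilyloxy)-6-hydroxycyclohexa-1,3-dien-1-yl]methyl benzoate (diene precursor; C5 silyl ether β, free C6 hydroxyl α)
Conditions: BzCl (1.05 equiv), 2,4,6-collidine, CH2Cl2, −78 to −40 °C
Reagents that add atoms: benzoyl chloride (6), O=C(Cl)c1ccccc1
Why: Selective acylation of the primary allylic hydroxyl over the secondary C6 hydroxyl, which is shielded by C1 and by the neighbouring silyl ether.

Step 11
Reactants: 14 [(5R,6R)-5-(tert-butyldimethylsilyloxy)-6-hydroxycyclohexa-1,3-dien-1-yl]methyl benzoate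
Product: 15 [(1S,4S,7S,8S)-8-(tert-butyldimethylsilyloxy)-7-hydroxy-2,3-dioxabicyclo[2.2.2]oct-5-en-1-yl]methyl benzoate (peroxide bridge from C1 to C4 on the α face)
Conditions: O2, tetraphenylporphyrin (cat.), visible light, CH2Cl2, −40 °C; cold filtration through silica, used at once
Reagents that add atoms: dioxygen, O=O
Why: Singlet oxygen, formed by energy transfer from the excited sensitiser, adds suprafacially to the ring-locked s-cis diene C1=C2–C3=C4 in a [4+2] cycloaddition, the established mode of photooxygenation of cyclohexa-1,3-dienes to 2,3-dioxabicyclo[2.2.2]oct-5-enes. The only ring closed is the 1,2-dioxene bridge C1–O–O–C4, formed by intermolecular cycloaddition and cleaved again in step 12, so no ring of the target is built here. The new centres C1 and C4 are set together, with both C–O bonds on one face because the addition is suprafacial. The face is chosen by the substrate: in the preferred half-chair the C6 hydroxyl and the C5 silyl ether are pseudo-axial on opposite faces, the hydroxyl hydrogen-bonds to the incoming oxygen (the hydroxyl-directing effect of allylic alcohols in non-polar solvent) and the silyl ether shields the β face, so both effects place the C1–O bond cis to the C6–O bond. The step needs π-facial selectivity and [4+2] rather than ene reactivity; the first rests on the cooperating C6–OH/C5–OTBS pair and the aprotic solvent, the second on the fixed s-cis geometry and the low temperature.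

Step 12
Reactants: 15 [(1S,4S,7S,8S)-8-(tert-butyldimethylsilyloxy)-7-hydroxy-2,3-dioxabicyclo[2.2.2]oct-5-en-1-yl]methyl benzoate
Product: 16 [(1S,4S,5R,6S)-5-(tert-butyldimethylsilyloxy)-1,4,6-trihydroxycyclohex-2-en-1-yl]methyl benzoate (C1, C4 and C6 hydroxyls α)
Conditions: thiourea (2.2 equiv), MeOH, 0 °C to rt
Reagents that add atoms: none
Why: Thiourea reduces the O–O bond of the bicyclic endoperoxide to the cis-1,4-diol without breaking a C–O bond, so C1 and C4 keep their configuration.

Step 13
Reactants: 16 [(1S,4S,5R,6S)-5-(tert-butyldimethylsilyloxy)-1,4,6-trihydroxycyclohex-2-en-1-yl]methyl benzoate; 4 benzoic acid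
Product: 17 [(1S,4R,5S,6S)-4-(benzoyloxy)-5-(tert-butyldimethylsilyloxy)-1,6-dihydroxycyclohex-2-en-1-yl]methyl benzoate (C4 benzoate β)
Conditions: BzOH, PPh3, DIAD, toluene, −20 to 0 °C
Reagents that add atoms: benzoic acid (4), OC(=O)c1ccccc1
Why: Mitsunobu reaction, in which only the secondary allylic C4 hydroxyl should be activated (C1 is tertiary, C6 lies between the quaternary C1 and the silyl ether) and SN2 attack of benzoate inverts C4 to R, trans to the C1 oxygen.

Step 14
Reactants: 17 [(1S,4R,5S,6S)-4-(benzoyloxy)-5-(tert-butyldimethylsilyloxy)-1,6-dihydroxycyclohex-2-en-1-yl]methyl benzoate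
Product: 18 [(1S,4R,5S,6S)-4-(benzoyloxy)-1,5,6-trihydroxycyclohex-2-en-1-yl]methyl benzoate (target)
Conditions: HF·pyridine, THF/pyridine, 0 °C to rt
Reagents that add atoms: none
Why: Acidic fluoride cleaves the secondary silyl ether, and the acidic medium is chosen so that the C4 benzoate does not migrate to the freed cis C5 hydroxyl.

**Compound list**

1 | ethyl benzoate | CCOC(=O)c1ccccc1 | starting material
2 | ethyl (5S,6R)-5,6-dihydroxycyclohexa-1,3-diene-1-carboxylate | CCOC(=O)C1=CC=C[C@H](O)[C@@H]1O | intermediate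
3 | ethyl (5S,6R)-5,6-dihydroxycyclohex-1-ene-1-carboxylate | CCOC(=O)C1=CCC[C@H](O)[C@@H]1O | intermediate
4 | benzoic acid | OC(=O)c1ccccc1 | starting material
5 | ethyl (5R,6R)-5-(benzoyloxy)-6-hydroxycyclohex-1-ene-1-carboxylate | CCOC(=O)C1=CCC[C@@H](OC(=O)c2ccccc2)[C@@H]1O | intermediate
6 | benzoyl chloride | O=C(Cl)c1ccccc1 | starting material
7 | ethyl (5R,6R)-5,6-bis(benzoyloxy)cyclohex-1-ene-1-carboxylate | CCOC(=O)C1=CCC[C@@H](OC(=O)c2ccccc2)[C@@H]1OC(=O)c1ccccc1 | intermediate
8 | ethyl (5R,6R)-5,6-bis(benzoyloxy)-3-bromocyclohex-1-ene-1-carboxylate (C3 epimers) | CCOC(=O)C1=CC(Br)C[C@@H](OC(=O)c2ccccc2)[C@@H]1OC(=O)c1ccccc1 | intermediate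
9 | ethyl (5R,6R)-5,6-bis(benzoyloxy)cyclohexa-1,3-diene-1-carboxylate | CCOC(=O)C1=CC=C[C@@H](OC(=O)c2ccccc2)[C@@H]1OC(=O)c1ccccc1 | intermediate
10 | ethyl (5R,6R)-5,6-dihydroxycyclohexa-1,3-diene-1-carboxylate | CCOC(=O)C1=CC=C[C@@H](O)[C@@H]1O | intermediate
11 | tert-butyldimethylsilyl chloride | CC(C)(C)[Si](C)(C)Cl | starting material
12 | ethyl (5R,6R)-5-(tert-butyldimethylsilyloxy)-6-hydroxycyclohexa-1,3-diene-1-carboxylate | CCOC(=O)C1=CC=C[C@@H](O[Si](C)(C)C(C)(C)C)[C@@H]1O | intermediate
13 | [(5R,6R)-5-(tert-butyldimethylsilyloxy)-6-hydroxycyclohexa-1,3-dien-1-yl]methanol | OCC1=CC=C[C@@H](O[Si](C)(C)C(C)(C)C)[C@@H]1O | intermediate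
14 | [(5R,6R)-5-(tert-butyldimethylsilyloxy)-6-hydroxycyclohexa-1,3-dien-1-yl]methyl benzoate | O=C(OCC1=CC=C[C@@H](O[Si](C)(C)C(C)(C)C)[C@@H]1O)c1ccccc1 | intermediate
15 | [(1S,4S,7S,8S)-8-(tert-butyldimethylsilyloxy)-7-hydroxy-2,3-dioxabicyclo[2.2.2]oct-5-en-1-yl]methyl benzoate | O=C(OC[C@]12C=C[C@H](OO1)[C@@H](O[Si](C)(C)C(C)(C)C)[C@@H]2O)c1ccccc1 | intermediate
16 | [(1S,4S,5R,6S)-5-(tert-butyldimethylsilyloxy)-1,4,6-trihydroxycyclohex-2-en-1-yl]methyl benzoate | O=C(OC[C@@]1(O)C=C[C@H](O)[C@@H](O[Si](C)(C)C(C)(C)C)[C@@H]1O)c1ccccc1 | intermediate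
17 | [(1S,4R,5S,6S)-4-(benzoyloxy)-5-(tert-butyldimethylsilyloxy)-1,6-dihydroxycyclohex-2-en-1-yl]methyl benzoate | O=C(OC[C@@]1(O)C=C[C@@H](OC(=O)c2ccccc2)[C@@H](O[Si](C)(C)C(C)(C)C)[C@@H]1O)c1ccccc1 | intermediate
18 | [(1S,4R,5S,6S)-4-(benzoyloxy)-1,5,6-trihydroxycyclohex-2-en-1-yl]methyl benzoate | O=C(OC[C@@]1(O)C=C[C@@H](OC(=O)c2ccccc2)[C@@H](O)[C@@H]1O)c1ccccc1 | target

**Step count and risks**

Total step count: 14. Longest linear sequence: 14 steps (1 to 18).

Steps most likely to fail:

Step 11. The photooxygenation may lose facial control (attack on the β face past the silyl ether), may turn into ene-type hydroperoxidation at the C7 or C6 hydrogens, or the endoperoxide may rearrange on handling. The fallback keeps the cis 1,4-dioxygenation but builds it in two polar steps. It sets out from 14. Hydroxyl-directed epoxidation with VO(acac)2 and t-BuOOH (CH2Cl2, 0 °C) should take the C1=C2 bond of the allylic alcohol on the face of the C6 hydroxyl and give the vinyl epoxide [(1S,2S,3R,6R)-3-(tert-butyldimethylsilyloxy)-2-hydroxy-7-oxabicyclo[4.1.0]hept-4-en-1-yl]methyl benzoate F2 (epoxide oxygen α). Opening with levulinic acid under Pd(PPh3)4 catalysis (zerovalent palladium, THF, 0 °C) proceeds by ionisation of the allylic C2–O bond with inversion and attack of the carboxylate at C4 with a second inversion, which should give the cis-1,4 hydroxy ester [(1S,4S,5S,6S)-5-(tert-butyldimethylsilyloxy)-1,6-dihydroxy-4-(4-oxopentanoyloxy)cyclohex-2-en-1-yl]methyl benzoate F3. Hydrazine acetate in pyridine/AcOH removes the levulinate in the presence of the benzoate and the route is rejoined at 16.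

Step 13. Benzoate has to enter C4 on the face of the neighbouring silyl ether, so substitution may be slow and give way to SN2' entry at C2, to elimination, or to consumption of the reagent by the cis C1/C6 diol as a cyclic phosphorane. The fallback replaces substitution by an oxidation/reduction pair and sets out from 15. Et3N (CH2Cl2, 0 °C) should bring about the Kornblum–DeLaMare rearrangement, regioselective because only C4 carries a bridgehead hydrogen, to the hydroxy enone [(1S,5S,6S)-5-(tert-butyldimethylsilyloxy)-1,6-dihydroxy-4-oxocyclohex-2-en-1-yl]methyl benzoate F4. Me4NBH(OAc)3 (MeCN/AcOH, −20 °C) delivers hydride within a boron alkoxide of the α hydroxyls on C6 and C1 (directed 1,3-anti reduction of a β-hydroxy ketone), which should give [(1S,4R,5R,6S)-5-(tert-butyldimethylsilyloxy)-1,4,6-trihydroxycyclohex-2-en-1-yl]methyl benzoate F5, the C4 epimer of 16. Benzoyl chloride and collidine at low temperature acylate the allylic C4 hydroxyl in preference to the more shielded C6 and tertiary C1 hydroxyls, and the route is rejoined at 17.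

Step 3. The Mitsunobu reaction may activate the C6 hydroxyl as well, through a cyclic dioxaphosphorane or with SN2' entry of benzoate at C2. Because step 4 benzoylates the second hydroxyl, a C6-inverted regioisomer would turn into the enantiomer of 7, so the site of inversion governs enantiomeric purity. The fallback fixes the site in a separate kinetic step and sets out from 3. p-Toluenesulfonyl chloride in pyridine at −20 °C should sulfonylate only the unhindered C5 hydroxyl to ethyl (5S,6R)-6-hydroxy-5-(p-toluenesulfonyloxy)cyclohex-1-ene-1-carboxylate F1. PhCO2Cs with 18-crown-6 in toluene at 80 °C should displace the sulfonate with inversion and rejoin the route at 5.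

Further compounds
F1 | step 3 | ethyl (5S,6R)-6-hydroxy-5-(p-toluenesulfonyloxy)cyclohex-1-ene-1-carboxylate | CCOC(=O)C1=CCC[C@H](OS(=O)(=O)c2ccc(C)cc2)[C@@H]1O
F2 | step 11 | [(1S,2S,3R,6R)-3-(tert-butyldimethylsilyloxy)-2-hydroxy-7-oxabicyclo[4.1.0]hept-4-en-1-yl]methyl benzoate | O=C(OC[C@@]12O[C@@H]1C=C[C@@H](O[Si](C)(C)C(C)(C)C)[C@@H]2O)c1ccccc1
F3 | step 11 | [(1S,4S,5S,6S)-5-(tert-butyldimethylsilyloxy)-1,6-dihydroxy-4-(4-oxopentanoyloxy)cyclohex-2-en-1-yl]methyl benzoate | O=C(OC[C@@]1(O)C=C[C@H](OC(=O)CCC(C)=O)[C@@H](O[Si](C)(C)C(C)(C)C)[C@@H]1O)c1ccccc1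
F4 | step 13 | [(1S,5S,6S)-5-(tert-butyldimethylsilyloxy)-1,6-dihydroxy-4-oxocyclohex-2-en-1-yl]methyl benzoate | O=C(OC[C@@]1(O)C=CC(=O)[C@@H](O[Si](C)(C)C(C)(C)C)[C@@H]1O)c1ccccc1
F5 | step 13 | [(1S,4R,5R,6S)-5-(tert-butyldimethylsilyloxy)-1,4,6-trihydroxycyclohex-2-en-1-yl]methyl benzoate | O=C(OC[C@@]1(O)C=C[C@@H](O)[C@@H](O[Si](C)(C)C(C)(C)C)[C@@H]1O)c1ccccc1
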